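Ring B is a catechol monoaryl ether: B3 carries the oxygen to ring A, the neighbouring B4 a free hydroxyl, and B1 the ketone chain. The route disconnects B3–B4 and B4–B5, so that B4 with its oxygen comes from one carbonyl ligand of chromium. Irradiation of a pentacarbonyl[aryloxy(dienyl)carbene]chromium complex under CO inserts that ligand at the carbene carbon, and the dienylketene closes by 6π electrocyclisation; one operation thus builds ring B, turns the carbene oxygen into the diaryl ether oxygen and frees the B4 phenol. The precursor is a (2Z)-penta-2,4-dienylidene complex whose carbene oxygen bears ring A as the methyl dihydroferulate unit and whose C3 carries a silyloxypropyl chain.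

Key step: step 6

Remark: ring B is numbered B1 (chain carbon) to B6; B2 is the CH between B1 and B3.
Remark: the Z-dienyl iodide is built by anti-carbomagnesiation of propargyl alcohol and methylenation, because vinylcopper reagents add poorly to unactivated 1-alkynes.
Remark: the carbon that becomes B4 is already a ligand of the precursor; the CO atmosphere only refills chromium, so the key step has no atom-adding reagent.
Assumption: (3-bromopropoxy)(tert-butyl)dimethylsilane, prop-2-yn-1-ol, Cr(CO)6, methyl 3-(4-hydroxy-3-methoxyphenyl)propanoate and 4-bromobenzene-1,3-diol are bought, as is methyl 3-(4-hydroxyphenyl)propanoate, which only the fallbacks use.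

Step 1
Reactants: 1 (3-bromopropoxy)(tert-butyl)dimethylsilane; 2 prop-2-yn-1-ol
Product: 5 (2Z)-5-[(tert-butyldimethylsilyl)oxy]-2-(iodomethylidene)pentan-1-ol, via Grignard reagent 3 (not isolated), via chelated alkenylmagnesium alkoxide 4 (not isolated)
Conditions: Mg, THF, rt; then 2 (0.4 equiv), CuI (10 mol %), Et2O/THF, −10 °C to rt; then I2, THF, −40 to 0 °C
Reagents that add atoms: iodine, [I][I]
Why: Copper-catalysed anti-carbomagnesiation of propargyl alcohol (Duboudin reaction) places the alkyl group on C2 and magnesium on C3 in a five-membered chelate, and iodinolysis with retention leaves iodine cis to the CH2OH carbon, which sets the cis relation needed later on B1=B2.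

Step 2
Reactants: 5 (2Z)-5-[(tert-butyldimethylsilyl)oxy]-2-(iodomethylidene)pentan-1-ol
Product: 6 (2Z)-5-[(tert-butyldimethylsilyl)oxy]-2-(iodomethylidene)pentanal
Conditions: MnO2 (excess), CH2Cl2, rt, dark; filtered through Celite and used at once
Reagents that add atoms: none
Why: Allylic alcohol oxidation on MnO2 runs at neutral pH on a solid surface, so the silyl ether and the alkenyl iodide are untouched and the Z-enal meets neither acid nor base.

Step 3
Reactants: 6 (2Z)-5-[(tert-butyldimethylsilyl)oxy]-2-(iodomethylidene)pentanal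
Product: 7 tert-butyl{[(4Z)-4-(iodomethylidene)hex-5-en-1-yl]oxy}dimethylsilane
Conditions: Ph3PCH3Br, KN(SiMe3)2, THF, −78 to 0 °C
Reagents that add atoms: methyltriphenylphosphonium bromide, C[P+](c1ccccc1)(c1ccccc1)c1ccccc1.[Br-]
Why: Wittig methylenation by the non-stabilised ylide is fast at the aldehyde at low temperature and creates no new stereo element, so iodine stays cis to the new vinyl group.

Step 4
Reactants: 7 tert-butyl{[(4Z)-4-(iodomethylidene)hex-5-en-1-yl]oxy}dimethylsilane; 8 chromium hexacarbonyl, Cr(CO)6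
Product: 11 tetramethylammonium pentacarbonyl{(2Z)-3-[3-(tert-butyldimethylsilyloxy)propyl]-1-oxidopenta-2,4-dien-1-ylidene}chromate, via dienyllithium 9 (not isolated), via lithium acylchromate 10 (not isolated)
Conditions: t-BuLi (2.05 equiv), Et2O, −78 °C; Cr(CO)6, Et2O, −78 °C to rt; Me4NBr, H2O, CH2Cl2 extraction
Reagents that add atoms: tetramethylammonium bromide, C[N+](C)(C)C.[Br-]
Why: Iodine–lithium exchange with retention of alkene geometry is followed by addition of the alkenyllithium to a CO ligand (Fischer acylmetalate synthesis) and cation metathesis to the storable ammonium salt.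

Step 5
Reactants: 11 tetramethylammonium pentacarbonyl{(2Z)-3-[3-(tert-butyldimethylsilyloxy)propyl]-1-oxidopenta-2,4-dien-1-ylidene}chromate; 12 methyl 3-(4-hydroxy-3-methoxyphenyl)propanoate
Product: 14 pentacarbonyl{(2Z)-3-[3-(tert-butyldimethylsilyloxy)propyl]-1-[2-methoxy-4-(3-methoxy-3-oxopropyl)phenoxy]penta-2,4-dien-1-ylidene}chromium, via acetoxycarbene complex 13 (not isolated)
Conditions: AcBr (1.05 equiv), CH2Cl2, −40 °C; then 12 (1.1 equiv), −40 to −20 °C; cold filtration (silica, pentane/Et2O, −20 °C), used at once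
Reagents that add atoms: none
Why: O-Acylation of the acylate gives an acyloxycarbene whose acetate is replaced by the phenol through addition–elimination at the carbene carbon (alcoholysis of acyloxycarbene complexes, a route known for aryloxy(alkenyl)carbene chromium complexes), and at −40 °C attack at the carbene carbon should outrun conjugate addition.

Step 6
Reactants: 14 pentacarbonyl{(2Z)-3-[3-(tert-butyldimethylsilyloxy)propyl]-1-[2-methoxy-4-(3-methoxy-3-oxopropyl)phenoxy]penta-2,4-dien-1-ylidene}chromium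
Product: 17 methyl 3-{4-[5-(3-{[tert-butyl(dimethyl)silyl]oxy}propyl)-2-hydroxyphenoxy]-3-methoxyphenyl}propanoate, via chromium-bound dienylketene 15 (not isolated), via cyclohexa-2,4-dienone 16 (not isolated)
Conditions: hν (medium-pressure Hg lamp, Pyrex), CO (1 atm), degassed THF, 0 °C; then air, filtration through Celite
Reagents that add atoms: none
Why: Proposed new method: light drives migration of a cis CO ligand onto the carbene carbon to give a chromium-bound (aryloxy)dienylketene, which forms B3–B4; thermal disrotatory 6π electrocyclisation of the cis-dienylketene then forms B4–B5 and closes the six-membered ring B as a cyclohexa-2,4-dienone, which enolises to the phenol. The closest known reaction type is the photochemical benzannulation of alkoxy(dienyl)carbene chromium complexes to ortho-alkoxyphenols; an aryloxy donor on an acyclic diene has not been shown. No stereocentre is formed, because B5 is a CH2 group in the dienone. The step needs the ketene carbon and the vinyl group cis on B1=B2, which the Z-iodide of step 1 secures, and it needs CO insertion to outrun chromium-centred closure to a cyclopentadiene, which the CO atmosphere and the low temperature favour. Regiochemistry follows from connectivity: the carbene oxygen becomes the B3 ether oxygen and the inserted CO the free B4 hydroxyl.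

Step 7
Reactants: 17 methyl 3-{4-[5-(3-{[tert-butyl(dimethyl)silyl]oxy}propyl)-2-hydroxyphenoxy]-3-methoxyphenyl}propanoate
Product: 18 methyl 3-{4-[2-(benzyloxy)-5-(3-{[tert-butyl(dimethyl)silyl]oxy}propyl)phenoxy]-3-methoxyphenyl}propanoate
Conditions: BnBr, K2CO3, DMF, rt
Reagents that add atoms: benzyl bromide, BrCc1ccccc1
Why: Williamson etherification of the only acidic OH; the benzyl group shields the electron-rich phenol during the oxidation and falls in the last step.

Step 8
Reactants: 18 methyl 3-{4-[2-(benzyloxy)-5-(3-{[tert-butyl(dimethyl)silyl]oxy}propyl)phenoxy]-3-methoxyphenyl}propanoate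
Product: 20 3-{4-[2-(benzyloxy)-5-(3-hydroxypropyl)phenoxy]-3-methoxyphenyl}propanoic acid, via lithium carboxylate 19 (not isolated)
Conditions: LiOH·H2O, THF/H2O, rt; then 2 M HCl to pH 1, THF/H2O, rt
Reagents that add atoms: lithium hydroxide, [Li+].[OH-]
Why: Saponification of the methyl ester is followed in the same pot by acid-catalysed solvolysis of the primary silyl ether, and the benzyl and diaryl ethers are inert to both.

Step 9
Reactants: 20 3-{4-[2-(benzyloxy)-5-(3-hydroxypropyl)phenoxy]-3-methoxyphenyl}propanoic acid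
Product: 22 3-{4-[2-(benzyloxy)-5-(2-carboxyethyl)phenoxy]-3-methoxyphenyl}propanoic acid, via aldehyde acid 21 (not isolated)
Conditions: TEMPO (20 mol %), PhI(OAc)2 (2.2 equiv), MeCN/H2O 1:1, rt
Reagents that add atoms: water, O
Why: TEMPO/PhI(OAc)2 oxidation in aqueous acetonitrile takes the primary alcohol through the aldehyde hydrate to the acid and spares benzyl ethers and electron-rich arenes.

Step 10
Reactants: 22 3-{4-[2-(benzyloxy)-5-(2-carboxyethyl)phenoxy]-3-methoxyphenyl}propanoic acid
Product: 24 3-{4-[2-(benzyloxy)-5-{3-[methoxy(methyl)amino]-3-oxopropyl}phenoxy]-3-methoxyphenyl}-N-methoxy-N-methylpropanamide, via bis(acyl imidazolide) 23 (not isolated)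
Conditions: 1,1'-carbonyldiimidazole (2.4 equiv), CH2Cl2, rt; then MeNH(OMe)·HCl (3 equiv), rt
Reagents that add atoms: N,O-dimethylhydroxylamine hydrochloride, CNOC.Cl
Why: Twofold Weinreb amide formation through the acyl imidazolides turns both chains into identical acylating ends.

Step 11
Reactants: 25 4-bromobenzene-1,3-diol
Product: 26 2,4-bis(benzyloxy)-1-bromobenzene
Conditions: BnBr (2.2 equiv), K2CO3, DMF, 60 °C
Reagents that add atoms: benzyl bromide, BrCc1ccccc1
Why: Twofold Williamson etherification; the bromine marks the later acylation site on the resorcinol ring.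

Step 12
Reactants: 24 3-{4-[2-(benzyloxy)-5-{3-[methoxy(methyl)amino]-3-oxopropyl}phenoxy]-3-methoxyphenyl}-N-methoxy-N-methylpropanamide; 26 2,4-bis(benzyloxy)-1-bromobenzene
Product: 29 3-{4-[2-(benzyloxy)-5-{3-[2,4-bis(benzyloxy)phenyl]-3-oxopropyl}phenoxy]-3-methoxyphenyl}-1-[2,4-bis(benzyloxy)phenyl]propan-1-one, via 2,4-bis(benzyloxy)phenyllithium 27 (not isolated), via bis(lithium hemiaminal) adduct 28 (not isolated)
Conditions: 26 (3 equiv), n-BuLi (2.9 equiv), THF, −78 °C; then 24, −78 to −20 °C; aq NH4Cl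
Reagents that add atoms: none
Why: Bromine–lithium exchange followed by Weinreb ketone synthesis stops each chain at the ketone through the chelated tetrahedral adduct, and the bromide fixes the acylation site, so no Friedel–Crafts step is needed that could close the arylpropanoic acids to indanones.

Step 13
Reactants: 29 3-{4-[2-(benzyloxy)-5-{3-[2,4-bis(benzyloxy)phenyl]-3-oxopropyl}phenoxy]-3-methoxyphenyl}-1-[2,4-bis(benzyloxy)phenyl]propan-1-one
Product: 30 verbenachalcone
Conditions: H2 (1 atm), 10% Pd/C, EtOAc/MeOH, rt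
Reagents that add atoms: none
Why: Hydrogenolysis of the five benzyl aryl ethers on Pd/C; the aryl ketones, deactivated by the electron-rich ring and hydrogen-bonded to the freed ortho hydroxyl, should not be reduced at 1 atm.

Compound list
1 | (3-bromopropoxy)(tert-butyl)dimethylsilane | BrCCCO[Si](C)(C)C(C)(C)C | starting material
2 | prop-2-yn-1-ol | C#CCO | starting material
3 | [3-(tert-butyldimethylsilyloxy)propyl]magnesium bromide | Br[Mg]CCCO[Si](C)(C)C(C)(C)C | intermediate (not isolated)
4 | 4-[3-(tert-butyldimethylsilyloxy)propyl]-2,5-dihydro-1,2-oxamagnesole (chelated alkenylmagnesium alkoxide, Mg cis to the CH2O carbon) | CC(C)(C)[Si](C)(C)OCCCC1=C[Mg]OC1 | intermediate (not isolated)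
5 | (2Z)-5-[(tert-butyldimethylsilyl)oxy]-2-(iodomethylidene)pentan-1-ol | OC/C(CCCO[Si](C)(C)C(C)(C)C)=C\I | intermediate
6 | (2Z)-5-[(tert-butyldimethylsilyl)oxy]-2-(iodomethylidene)pentanal | O=C/C(CCCO[Si](C)(C)C(C)(C)C)=C\I | intermediate
7 | tert-butyl{[(4Z)-4-(iodomethylidene)hex-5-en-1-yl]oxy}dimethylsilane | C=C/C(CCCO[Si](C)(C)C(C)(C)C)=C\I | intermediate
8 | chromium hexacarbonyl, Cr(CO)6 | O=C=[Cr](=C=O)(=C=O)(=C=O)(=C=O)=C=O | starting material
9 | [(1Z)-2-{3-[(tert-butyldimethylsilyl)oxy]propyl}buta-1,3-dien-1-yl]lithium | C=C/C(CCCO[Si](C)(C)C(C)(C)C)=C\[Li] | intermediate (not isolated)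
10 | lithium pentacarbonyl{(2Z)-3-[3-(tert-butyldimethylsilyloxy)propyl]-1-oxidopenta-2,4-dien-1-ylidene}chromate | [Li+].C=C/C(CCCO[Si](C)(C)C(C)(C)C)=C\C([O-])=[Cr](=C=O)(=C=O)(=C=O)(=C=O)=C=O | intermediate (not isolated)
11 | tetramethylammonium pentacarbonyl{(2Z)-3-[3-(tert-butyldimethylsilyloxy)propyl]-1-oxidopenta-2,4-dien-1-ylidene}chromate | C[N+](C)(C)C.C=C/C(CCCO[Si](C)(C)C(C)(C)C)=C\C([O-])=[Cr](=C=O)(=C=O)(=C=O)(=C=O)=C=O | intermediate
12 | methyl 3-(4-hydroxy-3-methoxyphenyl)propanoate | COC(=O)CCc1ccc(O)c(OC)c1 | starting material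
13 | pentacarbonyl{(2Z)-1-(acetyloxy)-3-[3-(tert-butyldimethylsilyloxy)propyl]penta-2,4-dien-1-ylidene}chromium | C=C/C(CCCO[Si](C)(C)C(C)(C)C)=C\C(OC(C)=O)=[Cr](=C=O)(=C=O)(=C=O)(=C=O)=C=O | intermediate (not isolated)
14 | pentacarbonyl{(2Z)-3-[3-(tert-butyldimethylsilyloxy)propyl]-1-[2-methoxy-4-(3-methoxy-3-oxopropyl)phenoxy]penta-2,4-dien-1-ylidene}chromium | C=C/C(CCCO[Si](C)(C)C(C)(C)C)=C\C(Oc1ccc(CCC(=O)OC)cc1OC)=[Cr](=C=O)(=C=O)(=C=O)(=C=O)=C=O | intermediate
15 | methyl 3-{4-[(3Z)-4-(3-{[tert-butyl(dimethyl)silyl]oxy}propyl)-1-oxohexa-1,3,5-trien-2-yl]oxy-3-methoxyphenyl}propanoate (dienylketene, formed on chromium, drawn as the free ligand) | C=C/C(CCCO[Si](C)(C)C(C)(C)C)=C\C(Oc1ccc(CCC(=O)OC)cc1OC)=C=O | intermediate (not isolated)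
16 | methyl 3-{4-[(3-(3-{[tert-butyl(dimethyl)silyl]oxy}propyl)-6-oxocyclohexa-1,3-dien-1-yl)oxy]-3-methoxyphenyl}propanoate (2-aryloxy-4-alkylcyclohexa-2,4-dien-1-one) | O=C1CC=C(CCCO[Si](C)(C)C(C)(C)C)C=C1Oc1ccc(CCC(=O)OC)cc1OC | intermediate (not isolated)
17 | methyl 3-{4-[5-(3-{[tert-butyl(dimethyl)silyl]oxy}propyl)-2-hydroxyphenoxy]-3-methoxyphenyl}propanoate | COC(=O)CCc1ccc(Oc2cc(CCCO[Si](C)(C)C(C)(C)C)ccc2O)c(OC)c1 | intermediate
18 | methyl 3-{4-[2-(benzyloxy)-5-(3-{[tert-butyl(dimethyl)silyl]oxy}propyl)phenoxy]-3-methoxyphenyl}propanoate | COC(=O)CCc1ccc(Oc2cc(CCCO[Si](C)(C)C(C)(C)C)ccc2OCc2ccccc2)c(OC)c1 | intermediate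
19 | lithium 3-{4-[2-(benzyloxy)-5-(3-{[tert-butyl(dimethyl)silyl]oxy}propyl)phenoxy]-3-methoxyphenyl}propanoate | [Li+].[O-]C(=O)CCc1ccc(Oc2cc(CCCO[Si](C)(C)C(C)(C)C)ccc2OCc2ccccc2)c(OC)c1 | intermediate (not isolated)
20 | 3-{4-[2-(benzyloxy)-5-(3-hydroxypropyl)phenoxy]-3-methoxyphenyl}propanoic acid | OC(=O)CCc1ccc(Oc2cc(CCCO)ccc2OCc2ccccc2)c(OC)c1 | intermediate
21 | 3-{4-[2-(benzyloxy)-5-(3-oxopropyl)phenoxy]-3-methoxyphenyl}propanoic acid | OC(=O)CCc1ccc(Oc2cc(CCC=O)ccc2OCc2ccccc2)c(OC)c1 | intermediate (not isolated)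
22 | 3-{4-[2-(benzyloxy)-5-(2-carboxyethyl)phenoxy]-3-methoxyphenyl}propanoic acid | OC(=O)CCc1ccc(Oc2cc(CCC(=O)O)ccc2OCc2ccccc2)c(OC)c1 | intermediate
23 | 3-{4-[2-(benzyloxy)-5-[3-(1H-imidazol-1-yl)-3-oxopropyl]phenoxy]-3-methoxyphenyl}-1-(1H-imidazol-1-yl)propan-1-one | O=C(CCc1ccc(Oc2cc(CCC(=O)n3ccnc3)ccc2OCc2ccccc2)c(OC)c1)n1ccnc1 | intermediate (not isolated)
24 | 3-{4-[2-(benzyloxy)-5-{3-[methoxy(methyl)amino]-3-oxopropyl}phenoxy]-3-methoxyphenyl}-N-methoxy-N-methylpropanamide | CON(C)C(=O)CCc1ccc(Oc2cc(CCC(=O)N(C)OC)ccc2OCc2ccccc2)c(OC)c1 | intermediate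
25 | 4-bromobenzene-1,3-diol | Oc1ccc(Br)c(O)c1 | starting material
26 | 2,4-bis(benzyloxy)-1-bromobenzene | Brc1ccc(OCc2ccccc2)cc1OCc1ccccc1 | intermediate
27 | 2,4-bis(benzyloxy)phenyllithium | [Li]c1ccc(OCc2ccccc2)cc1OCc1ccccc1 | intermediate (not isolated)
28 | twofold lithium N-methoxy-N-methyl hemiaminal adduct of 24 with 27 (both hemiaminal carbons unspecified, lost on work-up) | CON(C)C(O[Li])(CCc1ccc(Oc2cc(CCC(O[Li])(N(C)OC)c3ccc(OCc4ccccc4)cc3OCc3ccccc3)ccc2OCc2ccccc2)c(OC)c1)c1ccc(OCc2ccccc2)cc1OCc1ccccc1 | intermediate (not isolated)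
29 | 3-{4-[2-(benzyloxy)-5-{3-[2,4-bis(benzyloxy)phenyl]-3-oxopropyl}phenoxy]-3-methoxyphenyl}-1-[2,4-bis(benzyloxy)phenyl]propan-1-one | COc1cc(CCC(=O)c2ccc(OCc3ccccc3)cc2OCc2ccccc2)ccc1Oc1cc(CCC(=O)c2ccc(OCc3ccccc3)cc2OCc2ccccc2)ccc1OCc1ccccc1 | intermediate
30 | verbenachalcone, 1-(2,4-dihydroxyphenyl)-3-{4-[5-[3-(2,4-dihydroxyphenyl)-3-oxopropyl]-2-hydroxyphenoxy]-3-methoxyphenyl}propan-1-one | COc1cc(CCC(=O)c2ccc(O)cc2O)ccc1Oc1cc(CCC(=O)c2ccc(O)cc2O)ccc1O | target

Total step count: 13. Longest linear sequence: 12 steps (steps 1 to 10, 12 and 13); step 11 is a one-step side branch.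

Steps most likely to fail

Step 6. After photochemical loss or migration of CO, the cis-dienylcarbene may close through chromium to a cyclopentadiene without taking up CO. The B1=B2 double bond may also photoisomerise so that the ketene cannot close, or the labile aryloxycarbene may decompose before insertion. The fallback forms the B3–O bond by a copper-catalysed Ullmann diaryl ether coupling, which is known chemistry. It sets out from phenol 12. Methyl 3-(4-hydroxyphenyl)propanoate is iodinated ortho to the hydroxyl (N-iodosuccinimide, TsOH cat., MeCN) to methyl 3-(4-hydroxy-3-iodophenyl)propanoate F1. Benzylation (BnBr, K2CO3, DMF) gives methyl 3-[4-(benzyloxy)-3-iodophenyl]propanoate F2. Coupling of F2 with 12 (CuI, N,N-dimethylglycine, Cs2CO3, dioxane, 90 °C) gives methyl 3-{4-(benzyloxy)-3-[2-methoxy-4-(3-methoxy-3-oxopropyl)phenoxy]phenyl}propanoate F3. Saponification of both esters (LiOH·H2O, THF/H2O) comes back to the route at diacid 22.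

Step 5. The phenol may add in conjugate fashion to the electrophilic dienylcarbene, or it may exchange so slowly that the acyloxycarbene decomposes. The fallback gives up the carbene for this bond and arylates the phenol without any metal by a diaryliodonium salt. It sets out from phenol 12. Iodide F2, made as above, is oxidised and coupled with 1,3,5-trimethoxybenzene (mCPBA, TsOH·H2O, MeCN; then the arene) to [2-(benzyloxy)-5-(3-methoxy-3-oxopropyl)phenyl](2,4,6-trimethoxyphenyl)iodonium 4-methylbenzenesulfonate F4. The phenoxide of 12 (K2CO3, toluene, 50 °C) takes the ring-B aryl group from F4 and gives diester F3, and saponification returns to the route at diacid 22.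

Step 3. The β-iodoenal 6 may lose its geometry by reversible conjugate addition of halide or ylide, or the ylide may attack the iodide-bearing carbon. The fallback sets the geometry by syn silylstannation of an alkyne and never passes through an enal. It sets out from bromide 1. Alkylation of LiC≡CH·H2NCH2CH2NH2 (DMSO, rt) gives tert-butyl(dimethyl)(pent-4-yn-1-yloxy)silane F5. Addition of Me3Si–SnBu3 under Pd(PPh3)4 (THF, 65 °C) is syn, with tin on the internal carbon, and gives tert-butyl(dimethyl){[(4Z)-4-(tributylstannyl)-5-(trimethylsilyl)pent-4-en-1-yl]oxy}silane F6. Stille coupling with vinyl bromide (Pd(PPh3)4, CuI, DMF, 50 °C) gives tert-butyl(dimethyl){[(4Z)-4-[(trimethylsilyl)methylidene]hex-5-en-1-yl]oxy}silane F7. Iododesilylation with retention (N-iodosuccinimide, MeCN/ClCH2CN, 0 °C) comes back to the route at iodide 7.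

Further compounds
F1 | step 6 | methyl 3-(4-hydroxy-3-iodophenyl)propanoate | COC(=O)CCc1ccc(O)c(I)c1
F2 | step 6 | methyl 3-[4-(benzyloxy)-3-iodophenyl]propanoate | COC(=O)CCc1ccc(OCc2ccccc2)c(I)c1
F3 | step 6 | methyl 3-{4-(benzyloxy)-3-[2-methoxy-4-(3-methoxy-3-oxopropyl)phenoxy]phenyl}propanoate | COC(=O)CCc1ccc(Oc2cc(CCC(=O)OC)ccc2OCc2ccccc2)c(OC)c1
F4 | step 5 | [2-(benzyloxy)-5-(3-methoxy-3-oxopropyl)phenyl](2,4,6-trimethoxyphenyl)iodonium 4-methylbenzenesulfonate | COC(=O)CCc1ccc(OCc2ccccc2)c([I+]c2c(OC)cc(OC)cc2OC)c1.Cc1ccc(S(=O)(=O)[O-])cc1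
F5 | step 3 | tert-butyl(dimethyl)(pent-4-yn-1-yloxy)silane | C#CCCCO[Si](C)(C)C(C)(C)C
F6 | step 3 | tert-butyl(dimethyl){[(4Z)-4-(tributylstannyl)-5-(trimethylsilyl)pent-4-en-1-yl]oxy}silane | C[Si](C)(C)/C=C(\[Sn](CCCC)(CCCC)CCCC)CCCO[Si](C)(C)C(C)(C)C
F7 | step 3 | tert-butyl(dimethyl){[(4Z)-4-[(trimethylsilyl)methylidene]hex-5-en-1-yl]oxy}silane | C=C/C(CCCO[Si](C)(C)C(C)(C)C)=C\[Si](C)(C)C
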